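## The problem

Compound 20 is a lignan built on a tetrahydrofuran ring. With the ring numbered O1, C2, C3, C4, C5, C3 carries the benzylic methylene C7' with ring B and C4 carries the secondary carbinol carbon C7 with ring A; both arenes are 3-hydroxy-4-methoxyphenyl groups. Three contiguous stereocentres must be set, C3 (R), C4 (S) and C7 (S). The two ring substituents are cis, the less stable arrangement, so the ring centres must be made under kinetic control and C4 must not stay next to a carbonyl group under equilibrating conditions. C3 and C4 can be created together by adding two hydrogen atoms to one face of a C3=C4 double bond, whereas the exocyclic centre C7 must be induced from C4. For aryl addition to a C7 aldehyde, the Felkin–Anh model (C3 with its benzyl group as the large substituent) and a chelate through O1 both lead to the (S)-carbinol. The C7 carbinol is a 4-methoxybenzylic alcohol that ionises in acid and is lost on hydrogenolysis, and the phenols must be masked against organomagnesium reagents, which points to silyl ethers removed by fluoride at the end. The enabling feature is the chain C2–C3–C4–C7: four carbons with an oxygen on each end (O1 on C2, the carbinol oxygen on C7). This is but-2-yne-1,4-diol 6 once C3=C4 is read as a former triple bond, so only the benzyl group on C3 and the single carbon C5 on C4 remain to be added, with the C2 alkoxide placed to direct both events.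

## Retrosynthesis

**O–Si bonds.** Target 20 is traced to its bis(silyl) ether 19. The tert-butyldimethylsilyl groups on both phenols survive magnesium reagents, hydride, Lewis acid and oxidant, and are removed by buffered fluoride without acid or hydrogenolysis, which the benzylic carbinol would not tolerate. Benzyl ethers were rejected for that reason.

**C7–aryl bond.** Cutting the bond between C7 and ring A gives the cis aldehyde 18 and the arylmagnesium bromide 17. The neighbouring cut, C4–C7, would need a C4 nucleophile cis to the benzyl group and offers no such handle. Reducing an aryl ketone is less attractive, because in the Felkin–Anh arrangement hydride would enter where the aryl group must end up. Aldehyde 18 has one stereocentre fewer at the exocyclic position and one arene fewer. The forward step must add faster than it enolises, since C4 is epimerisable in 18.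

**Oxidation levels at C7 and C5.** Aldehyde 18 comes from the primary alcohol 14. The ether carbon C5 of 14 is traced through lactol 13 to the carbonyl carbon of the cis hydroxymethyl lactone 12. This places a carbonyl at C5 and a free hydroxymethyl at C7, which is the pattern a carboxylation of a butynediol-derived alkenylmetal delivers. The forward steps are a lactone-to-ether reduction in two operations and a non-basic oxidation.

**C3–H and C4–H bonds.** Removing the two cis hydrogen atoms from 12 gives the achiral butenolide 11 with a tetrasubstituted C3=C4 bond. Syn addition to this ring alkene can only give the cis product, which a conjugate reduction followed by protonation would not guarantee. A chiral catalyst must choose the face. This is the demanding step of the plan, and the free C7 hydroxyl and the lactone carbonyl are kept as binding sites for it.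

**C3–C7', C4–C5 and C5–O1 bonds (key disconnection).** Butenolide 11 is taken apart into the benzylmagnesium chloride 5, but-2-yne-1,4-diol 6 and carbon dioxide 7. Intermediates are the dialkoxide 8, the chelated alkenylmagnesium 9 and the Z hydroxy acid 10. A stepwise construction on a preformed butenolide would need separate C-benzylation and hydroxymethylation. Here three skeletal bonds and the ring arise in one flask from bulk chemicals, and the symmetry of 6 removes any regiochemical question. The forward reaction must be an anti addition, so that the carboxyl group ends cis to the C2 oxygen.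

**Reagents.** Reagent 5 is traced through chloride 4, alcohol 3 and silyl ether 2 to isovanillin 1. Reagent 17 comes from aryl bromide 16 and 5-bromo-2-methoxyphenol 15. Both arenes are bought with their oxygen pattern in place.

## Roads not taken

**Alternative 1:** This road cuts C3–C7' and C4–C7, and later C7–C7'.
- **Forward key step.** Amide A2, a ring B arylacetamide whose nitrogen lies in a C2-symmetric trans-2,5-dimethylpyrrolidine ring (enantiomer chosen for the C3 and C4 configuration of 20), would be activated with Tf2O and a hindered pyridine base and joined to 2,5-dihydrofuran A1 in a keteniminium [2+2] cycloaddition. Hydrolysis gives the cis-fused cyclobutanone A3, whose carbonyl carbon is C7 and whose aryl-bearing carbon is C7'. Adding the ring A aryl nucleophile to C7 and alkoxide-driven cleavage of the strained C7–C7' bond would give the cis aryl ketone A4, which must then be reduced at C7.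
- **Merits.** The ring A1 is bought. The cis relationship follows from the ring fusion and not from a hydrogenation. The auxiliary gives absolute control in a reaction class with good precedent. No tetrasubstituted alkene has to be reduced.
- **Weak points.** Monosubstituted aryl keteniminium ions are more prone to side reactions than disubstituted ones, the electron-rich arene can itself attack the activated amide, and A1 is an inductively deactivated alkene. The cleavage releases A4 under basic conditions with C4 next to a ketone and cis to its neighbour, so epimerisation to trans threatens. In the reduction of A4 the Felkin–Anh preference puts hydride where the aryl group of 20 must be, so reagent control would have to overrule the substrate.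
- **Comparison.** For C3 and C4 this road stands on firmer ground than step 6 of the chosen plan and is not longer. The chosen plan sets against it that C7 is formed by aryl addition to aldehyde 18, where steric and chelate control agree, that C4 never sits beside a ketone in base, and that no stoichiometric auxiliary is consumed.

**Alternative 2:** This road cuts C2–C3 and C4–C5.
- **Forward key step.** The 1,3-dipole released by CsF from chloromethyl (trimethylsilyl)methyl ether A6 would add across the double bond of the enantioenriched 5-aryl butenolide A5. In A5 the aryl-bearing carbon is C7' with ring B as its benzyl ether and the lactone carbonyl is C7. Addition anti to the aryl group gives the cis-fused bicyclic lactone A7. Hydrogenolysis of the benzylic lactone C–O bond with H2 over Pd/C would erase the directing stereocentre, free the phenol and leave the cis acid A8.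
- **Merits.** The tetrahydrofuran ring and both ring stereocentres come from one concerted step. One easily made stereocentre relays its information and then vanishes. No tetrasubstituted alkene is hydrogenated.
- **Weak points.** The γ-hydrogen of A5 is allylic, benzylic and next to oxygen, so the basic fluoride source can racemise A5 or move its double bond before the dipole arrives. Non-stabilised dipoles of this kind need an excess of A6 and oligomerise. The C7 carboxyl group of A8 must still be taken to the aldehyde level and arylated exactly as in steps 11 and 12, so nothing is saved at the C7 end.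
- **Comparison.** If A5 keeps its configuration, ring stereocontrol is at least as good as in the chosen plan. The chosen plan sets against it an achiral, configurationally safe sequence up to step 6, cheaper building blocks (6 and 7), three skeletal bonds in one operation, and a C7 carbon that already has the alcohol oxidation level.

**Alternative 3:** This road cuts the ring bond C3–C4 and the C7'–aryl bond.
- **Forward key step.** The allyl ether A9 of a bromohydrin, already carrying the C7 silyl ether with ring A, would be treated with CoCl2, Ph2PCH2CH2PPh2 and the arylmagnesium bromide 17, which also serves for ring B because the two arenes are identical. The C4 radical closes 5-exo onto the allyl group, and the exocyclic C7' radical is captured by an aryl–cobalt species to give the tris(silyl) ether A10. One deprotection would then give 20.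
- **Merits.** It is the shortest and most convergent road. The ring and the second arene arrive in one step, and C7 can be set beforehand by a reliable method.
- **Weak points.** C3 and C4 are set by the kinetic preferences of an open-shell cyclisation. The usual preference of 1-substituted hex-5-enyl radicals for cis closure helps, but it is moderate. Induction from C7 to C4 is not secured. A β-silyloxy bromide can be lost by reductive elimination to an alkene under low-valent cobalt and excess 17. The resulting diastereomers would be hard to separate.
- **Comparison.** In step count and convergence this road is clearly better. The chosen plan sets against it that each stereocentre has a defined controlling element: syn hydrogen delivery enforces cis, and two converging models set C7.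

Key step: step 5

Remark on the chemistry: the sense of induction in step 6 is assigned by analogy with the quadrant model for Ru(OAc)2(BINAP) hydrogenation of allylic alcohols, which calls for (R)-BINAP. If the correlation proves opposite, the (S)-ligand is used and nothing else changes.

## Route

Step 1
Reactants: 1 isovanillin (3-hydroxy-4-methoxybenzaldehyde)
Product: 2 3-(tert-butyldimethylsilyloxy)-4-methoxybenzaldehyde
Conditions: TBSCl, imidazole, DMF, 0 °C → rt
Reagents that add atoms: tert-butyldimethylsilyl chloride, CC(C)(C)[Si](C)(C)Cl
Why: Standard silylation of a phenol with imidazole as base; the aldehyde is untouched and the aryl silyl ether tolerates the hydride, magnesium and Lewis-acid steps that follow.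

Step 2
Reactants: 2 3-(tert-butyldimethylsilyloxy)-4-methoxybenzaldehyde
Product: 3 [3-(tert-butyldimethylsilyloxy)-4-methoxyphenyl]methanol
Conditions: NaBH4, THF/MeOH, 0 °C
Reagents that add atoms: none
Why: Borohydride reduction of an aromatic aldehyde; a short reaction at 0 °C keeps the phenolic silyl ether from methanolysis.

Step 3
Reactants: 3 [3-(tert-butyldimethylsilyloxy)-4-methoxyphenyl]methanol
Product: 4 tert-butyl[5-(chloromethyl)-2-methoxyphenoxy]dimethylsilane
Conditions: MsCl, i-Pr2NEt, CH2Cl2, 0 °C → rt
Reagents that add atoms: methanesulfonyl chloride, CS(=O)(=O)Cl (supplies the chlorine)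
Why: Mesylation of the electron-rich benzylic alcohol followed by displacement of the mesylate by chloride in the same flask; the hindered amine buffers the acid, spares the silyl ether and does not quaternise the chloride.

Step 4
Reactants: 4 tert-butyl[5-(chloromethyl)-2-methoxyphenoxy]dimethylsilane
Product: 5 [3-(tert-butyldimethylsilyloxy)-4-methoxybenzyl]magnesium chloride (titrated solution, used at once)
Conditions: Mg turnings (excess, I2-activated), THF/Et2O, 0 °C, slow addition at high dilution
Reagents that add atoms: magnesium, [Mg]
Why: Grignard formation by insertion of magnesium into the benzylic C–Cl bond; slow addition to excess metal at low concentration limits Wurtz homocoupling.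

Step 5
Reactants: 6 but-2-yne-1,4-diol; 5 [3-(tert-butyldimethylsilyloxy)-4-methoxybenzyl]magnesium chloride; 7 carbon dioxide
Product: 11 4-{[3-(tert-butyldimethylsilyloxy)-4-methoxyphenyl]methyl}-3-(hydroxymethyl)furan-2(5H)-one, via bis(chloromagnesium) dialkoxide 8 (not isolated), via chelated alkenylmagnesium oxamagnesacycle 9 (not isolated), via Z hydroxy acid 10 (not isolated)
Conditions: MeMgCl (2.0 equiv), THF, 0 °C; 5 (1.5 equiv), CuI (10 mol %), 0 → 40 °C; CO2 (7), −20 °C → rt; 2 M HCl, rt
Reagents that add atoms: methylmagnesium chloride, C[Mg]Cl (its chloromagnesium units sit on the oxygen atoms of intermediates 8 and 9; none of its atoms remains in 11)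
Why: MeMgCl first turns 6 into the bis(chloromagnesium) alkoxide 8, so that none of reagent 5 is spent as a base. Catalysed by CuI (monovalent copper), the benzyl group of 5 is then delivered to the alkyne carbon next to one alkoxide (C3) while magnesium ends on C4 and is held by that alkoxide in the five-membered oxamagnesacycle 9; the closest known reaction type is the CuI-catalysed anti carbomagnesiation of propargylic alkoxides, which is documented for but-2-yne-1,4-diol itself. The chelate makes the addition anti, so the C4–Mg bond is cis to the C2 oxygen and trans to the new benzyl group, and the symmetry of 6 removes any regiochemical question. Carboxylation of the alkenyl–magnesium bond by 7 proceeds with retention and forms C4–C5. Acidification liberates the Z hydroxy acid 10, whose C2 hydroxyl lies cis to the carboxyl group and closes the butenolide ring by a 5-exo-trig acyl substitution (bond C5–O1); the geminal hydroxymethyl group C7 could only form a four-membered lactone and stays free. No stereocentre is created. The only selectivity the step needs is the anti geometry, and the alkoxide chelate secures it; three skeletal bonds (C3–C7', C4–C5, C5–O1) and the whole ring are assembled in one flask.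

Step 6
Reactants: 11 4-{[3-(tert-butyldimethylsilyloxy)-4-methoxyphenyl]methyl}-3-(hydroxymethyl)furan-2(5H)-one
Product: 12 (3R,4R)-4-{[3-(tert-butyldimethylsilyloxy)-4-methoxyphenyl]methyl}-3-(hydroxymethyl)oxolan-2-one (cis lactone)
Conditions: H2 (100 atm), Ru(OAc)2[(R)-BINAP] (2 mol %), MeOH, 30 °C
Reagents that add atoms: none
Why: Proposed new method: Ru(OAc)2(BINAP) (divalent ruthenium) hydrogenates allylic alcohols through a ruthenium alkoxide hydride that inserts the bound alkene, and β-substituted butenolides through carbonyl-assisted binding; in 11 the C7 hydroxyl and the lactone carbonyl flank the C3=C4 bond and should hold it on the metal although it is tetrasubstituted, both hydrogen atoms then arrive on the same face (cis product, C3 and C4 set together) and the ligand chooses that face; the closest known reaction types are the Ru(OAc)2(BINAP)-catalysed hydrogenation of geraniol-type allylic alcohols and of trisubstituted butenolides, and the cis-selective enantioselective hydrogenation of tetrasubstituted 2,3-dialkylcyclopent-2-enones that carry a chelating ester arm.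

Step 7
Reactants: 12 (3R,4R)-4-{[3-(tert-butyldimethylsilyloxy)-4-methoxyphenyl]methyl}-3-(hydroxymethyl)oxolan-2-one
Product: 13 (3R,4R)-4-{[3-(tert-butyldimethylsilyloxy)-4-methoxyphenyl]methyl}-3-(hydroxymethyl)oxolan-2-ol (lactol, both anomers)
Conditions: i-Bu2AlH (2.5 equiv), CH2Cl2, −78 °C; aq. potassium sodium tartrate
Reagents that add atoms: none
Why: Partial reduction of a γ-lactone to the lactol; the first equivalent of hydride is consumed by the free hydroxyl, and the aluminium hemiacetal is stable at −78 °C, so neither over-reduction nor epimerisation at C4 is expected.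

Step 8
Reactants: 13 (3R,4R)-4-{[3-(tert-butyldimethylsilyloxy)-4-methoxyphenyl]methyl}-3-(hydroxymethyl)oxolan-2-ol
Product: 14 [(3R,4R)-4-{[3-(tert-butyldimethylsilyloxy)-4-methoxyphenyl]methyl}oxolan-3-yl]methanol (cis)
Conditions: Et3SiH (5 equiv), BF3·OEt2 (2 equiv), CH2Cl2, −78 → −30 °C
Reagents that add atoms: none
Why: Ionic hydrogenation of a lactol: the Lewis acid ionises the anomeric hydroxyl to the cyclic oxocarbenium ion and the silane delivers hydride to C5; no stereocentre is touched as long as the ion is reduced faster than it loses the C4 proton, which excess silane at low temperature should ensure.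

Step 9
Reactants: 15 5-bromo-2-methoxyphenol
Product: 16 (5-bromo-2-methoxyphenoxy)(tert-butyl)dimethylsilane
Conditions: TBSCl, imidazole, DMF, rt
Reagents that add atoms: tert-butyldimethylsilyl chloride, CC(C)(C)[Si](C)(C)Cl
Why: Standard phenol silylation; the aryl bromide is inert.

Step 10
Reactants: 16 (5-bromo-2-methoxyphenoxy)(tert-butyl)dimethylsilane
Product: 17 [3-(tert-butyldimethylsilyloxy)-4-methoxyphenyl]magnesium bromide (titrated solution)
Conditions: Mg turnings (I2-activated), THF, 50 °C
Reagents that add atoms: magnesium, [Mg]
Why: Grignard formation from an aryl bromide; the silyloxy group is meta to the metal, so no silyl migration to carbon is possible.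

Step 11
Reactants: 14 [(3R,4R)-4-{[3-(tert-butyldimethylsilyloxy)-4-methoxyphenyl]methyl}oxolan-3-yl]methanol
Product: 18 (3S,4R)-4-{[3-(tert-butyldimethylsilyloxy)-4-methoxyphenyl]methyl}oxolane-3-carbaldehyde (cis; used crude at once)
Conditions: Dess–Martin periodinane, NaHCO3, CH2Cl2, 0 °C → rt
Reagents that add atoms: none
Why: Dess–Martin oxidation of a primary alcohol under buffered, non-basic conditions, chosen so that the α-centre C4 of the cis aldehyde is not epimerised.

Step 12
Reactants: 18 (3S,4R)-4-{[3-(tert-butyldimethylsilyloxy)-4-methoxyphenyl]methyl}oxolane-3-carbaldehyde; 17 [3-(tert-butyldimethylsilyloxy)-4-methoxyphenyl]magnesium bromide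
Product: 19 (S)-[3-(tert-butyldimethylsilyloxy)-4-methoxyphenyl][(3S,4R)-4-{[3-(tert-butyldimethylsilyloxy)-4-methoxyphenyl]methyl}oxolan-3-yl]methanol
Conditions: 17 (1.5 equiv), MgBr2·OEt2 (1.5 equiv), CH2Cl2/THF, −78 °C; pH 7 buffer
Reagents that add atoms: none
Why: Grignard addition to an α-chiral aldehyde, with C7 set by 1,2-induction from C4: in the Felkin–Anh arrangement the bulkier ring carbon C3 with its cis benzyl group lies anti to the incoming aryl group, and in the magnesium chelate between the carbonyl oxygen and O1 the aryl group likewise enters anti to C3. Both models give Re-face attack and the (S)-carbinol, and fast addition at −78 °C should outrun enolisation.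

Step 13
Reactants: 19 (S)-[3-(tert-butyldimethylsilyloxy)-4-methoxyphenyl][(3S,4R)-4-{[3-(tert-butyldimethylsilyloxy)-4-methoxyphenyl]methyl}oxolan-3-yl]methanol
Product: 20 (S)-(3-hydroxy-4-methoxyphenyl)[(3S,4R)-4-(3-hydroxy-4-methoxybenzyl)oxolan-3-yl]methanol
Conditions: Bu4NF (2.5 equiv), AcOH (2.5 equiv), THF, 0 °C → rt
Reagents that add atoms: none
Why: Fluoride cleavage of the two aryl silyl ethers; acetic acid protonates the phenoxides, and the medium is never acidic enough to ionise the 4-methoxybenzylic alcohol.

## Compound list

1 | isovanillin (3-hydroxy-4-methoxybenzaldehyde) | COc1ccc(C=O)cc1O | starting material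
2 | 3-(tert-butyldimethylsilyloxy)-4-methoxybenzaldehyde | COc1ccc(C=O)cc1O[Si](C)(C)C(C)(C)C | intermediate
3 | [3-(tert-butyldimethylsilyloxy)-4-methoxyphenyl]methanol | COc1ccc(CO)cc1O[Si](C)(C)C(C)(C)C | intermediate
4 | tert-butyl[5-(chloromethyl)-2-methoxyphenoxy]dimethylsilane | COc1ccc(CCl)cc1O[Si](C)(C)C(C)(C)C | intermediate
5 | [3-(tert-butyldimethylsilyloxy)-4-methoxybenzyl]magnesium chloride | COc1ccc(C[Mg]Cl)cc1O[Si](C)(C)C(C)(C)C | intermediate
6 | but-2-yne-1,4-diol | OCC#CCO | starting material
7 | carbon dioxide | O=C=O | starting material
8 | bis(chloromagnesium) but-2-yne-1,4-diolate | Cl[Mg]OCC#CCO[Mg]Cl | intermediate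
9 | 4-{[3-(tert-butyldimethylsilyloxy)-4-methoxyphenyl]methyl}-3-[(chloromagnesiooxy)methyl]-2,5-dihydro-1,2-oxamagnesole (magnesium on C4 bound to the C2 oxygen, benzyl group trans to magnesium) | COc1ccc(CC2=C(CO[Mg]Cl)[Mg]OC2)cc1O[Si](C)(C)C(C)(C)C | intermediate
10 | (2Z)-3-{[3-(tert-butyldimethylsilyloxy)-4-methoxyphenyl]methyl}-4-hydroxy-2-(hydroxymethyl)but-2-enoic acid | OC/C(Cc1ccc(OC)c(O[Si](C)(C)C(C)(C)C)c1)=C(/CO)C(O)=O | intermediate
11 | 4-{[3-(tert-butyldimethylsilyloxy)-4-methoxyphenyl]methyl}-3-(hydroxymethyl)furan-2(5H)-one | COc1ccc(CC2=C(CO)C(=O)OC2)cc1O[Si](C)(C)C(C)(C)C | intermediate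
12 | (3R,4R)-4-{[3-(tert-butyldimethylsilyloxy)-4-methoxyphenyl]methyl}-3-(hydroxymethyl)oxolan-2-one (cis) | COc1ccc(C[C@H]2COC(=O)[C@H]2CO)cc1O[Si](C)(C)C(C)(C)C | intermediate
13 | (3R,4R)-4-{[3-(tert-butyldimethylsilyloxy)-4-methoxyphenyl]methyl}-3-(hydroxymethyl)oxolan-2-ol (both anomers at the lactol carbon) | COc1ccc(C[C@H]2COC(O)[C@H]2CO)cc1O[Si](C)(C)C(C)(C)C | intermediate
14 | [(3R,4R)-4-{[3-(tert-butyldimethylsilyloxy)-4-methoxyphenyl]methyl}oxolan-3-yl]methanol (cis) | COc1ccc(C[C@H]2COC[C@H]2CO)cc1O[Si](C)(C)C(C)(C)C | intermediate
15 | 5-bromo-2-methoxyphenol | COc1ccc(Br)cc1O | starting material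
16 | (5-bromo-2-methoxyphenoxy)(tert-butyl)dimethylsilane | COc1ccc(Br)cc1O[Si](C)(C)C(C)(C)C | intermediate
17 | [3-(tert-butyldimethylsilyloxy)-4-methoxyphenyl]magnesium bromide | COc1ccc([Mg]Br)cc1O[Si](C)(C)C(C)(C)C | intermediate
18 | (3S,4R)-4-{[3-(tert-butyldimethylsilyloxy)-4-methoxyphenyl]methyl}oxolane-3-carbaldehyde (cis) | COc1ccc(C[C@H]2COC[C@H]2C=O)cc1O[Si](C)(C)C(C)(C)C | intermediate
19 | (S)-[3-(tert-butyldimethylsilyloxy)-4-methoxyphenyl][(3S,4R)-4-{[3-(tert-butyldimethylsilyloxy)-4-methoxyphenyl]methyl}oxolan-3-yl]methanol | COc1ccc(C[C@H]2COC[C@H]2[C@H](O)c2ccc(OC)c(O[Si](C)(C)C(C)(C)C)c2)cc1O[Si](C)(C)C(C)(C)C | intermediate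
20 | (S)-(3-hydroxy-4-methoxyphenyl)[(3S,4R)-4-(3-hydroxy-4-methoxybenzyl)oxolan-3-yl]methanol | COc1ccc(C[C@H]2COC[C@H]2[C@H](O)c2ccc(OC)c(O)c2)cc1O | target

## Step count and risks

Total step count: 13. Longest linear sequence: 11 steps (steps 1–8 and 11–13); steps 9 and 10 prepare reagent 17 on a side branch.

**Step 6 (asymmetric hydrogenation).**
- Most likely failure: slow or absent insertion of the tetrasubstituted C3=C4 bond into the ruthenium hydride, or weak discrimination between the alkene faces, because the two substituents on C3 (CH2O and CH2Ar) are of similar size.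
- Fallback: it sets out from 11 and returns at 12. Hydrogenation over Rh/Al2O3 in ethyl acetate, a reliable syn addition with little allylic C–O hydrogenolysis, should give the racemic cis lactone F1. Kinetic resolution of its primary alcohol with Burkholderia cepacia lipase and vinyl acetate in tert-butyl methyl ether should leave one enantiomer as alcohol and convert the other to its acetate. If the (3S,4S)-enantiomer is acylated to acetate F2, the remaining alcohol is 12 and is carried on. If the enzyme prefers the other antipode, the (3R,4R)-acetate F3 is collected and returned to 12 by methanolysis with the same lipase, without base. Half of the material is lost, but every operation is of a known type.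

**Step 5 (key step).**
- Most likely failure: copper-promoted homocoupling of the benzyl reagent before it adds, loss of the alkenylmagnesium 9 by β-elimination of the C7 oxide to an allene on warming, and sluggish capture of CO2 by the hindered, chelated tetrasubstituted alkenyl–magnesium bond.
- Fallback: it sets out from 6 and 5 and returns at 11. Intermediate 9 is quenched with iodine to give (2Z)-2-{[3-(tert-butyldimethylsilyloxy)-4-methoxyphenyl]methyl}-3-iodobut-2-ene-1,4-diol F4. The one-carbon unit is then introduced by carbonylative lactonisation with CO (1 atm), PdCl2(PPh3)2 and K2CO3 in THF. The acyl–palladium intermediate is trapped by the cis C2 hydroxyl, so the same C4–C5 and C5–O1 bonds are formed.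

**Step 12 (aryl addition).**
- Most likely failure: deprotonation of aldehyde 18 by the basic Grignard reagent with loss of the cis configuration at C4, or incomplete facial selectivity if the chelate is not populated.
- Fallback: it sets out from 16 and 18 and returns at 19. Bromide 16 is converted by n-BuLi and B(OMe)3 into [3-(tert-butyldimethylsilyloxy)-4-methoxyphenyl]boronic acid F5. Boron–zinc exchange with Et2Zn in toluene gives the aryl(ethyl)zinc F6. This weakly basic reagent is added to 18 with a catalytic chiral amino alcohol (3-exo-morpholinoisoborneol, in the enantiomer that directs aryl transfer to the Re face), so that catalyst control reinforces the substrate preference.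

**Step 8 (lactol reduction).**
- Most likely failure: the oxocarbenium ion is diverted before hydride arrives, either by Friedel–Crafts closure onto ring B at the position para to the silyloxy group (a six-membered ring) or by loss of the C4 proton to an enol ether, which scrambles the cis relationship.
- Fallback: it sets out from 12 and returns at 14, and avoids the cation altogether. The hydroxyl of 12 is protected (Ph3CCl, pyridine) as the trityl ether F7. LiBH4 reduces the lactone to the 1,4-diol F8, in which C4 remains a stereocentre because its two oxygenated carbons are differentiated. Mitsunobu cyclodehydration (PPh3, diisopropyl azodicarboxylate) closes the ring to the trityl ether F9. Pyridinium p-toluenesulfonate in methanol removes the trityl group without touching the aryl silyl ether and gives 14.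

## Further compounds

F1 | step 6 | racemic cis lactone, rac-(3R,4R)-4-{[3-(tert-butyldimethylsilyloxy)-4-methoxyphenyl]methyl}-3-(hydroxymethyl)oxolan-2-one (1:1 mixture of 12 and its enantiomer) | COc1ccc(C[C@H]2COC(=O)[C@H]2CO)cc1O[Si](C)(C)C(C)(C)C.COc1ccc(C[C@@H]2COC(=O)[C@@H]2CO)cc1O[Si](C)(C)C(C)(C)C
F2 | step 6 | [(3S,4S)-4-{[3-(tert-butyldimethylsilyloxy)-4-methoxyphenyl]methyl}-2-oxooxolan-3-yl]methyl acetate | COc1ccc(C[C@@H]2COC(=O)[C@@H]2COC(C)=O)cc1O[Si](C)(C)C(C)(C)C
F3 | step 6 | [(3R,4R)-4-{[3-(tert-butyldimethylsilyloxy)-4-methoxyphenyl]methyl}-2-oxooxolan-3-yl]methyl acetate | COc1ccc(C[C@H]2COC(=O)[C@H]2COC(C)=O)cc1O[Si](C)(C)C(C)(C)C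
F4 | step 5 | (2Z)-2-{[3-(tert-butyldimethylsilyloxy)-4-methoxyphenyl]methyl}-3-iodobut-2-ene-1,4-diol | OC/C(Cc1ccc(OC)c(O[Si](C)(C)C(C)(C)C)c1)=C(/CO)I
F5 | step 12 | [3-(tert-butyldimethylsilyloxy)-4-methoxyphenyl]boronic acid | COc1ccc(B(O)O)cc1O[Si](C)(C)C(C)(C)C
F6 | step 12 | [3-(tert-butyldimethylsilyloxy)-4-methoxyphenyl](ethyl)zinc | CC[Zn]c1ccc(OC)c(O[Si](C)(C)C(C)(C)C)c1
F7 | step 8 | (3R,4R)-4-{[3-(tert-butyldimethylsilyloxy)-4-methoxyphenyl]methyl}-3-[(trityloxy)methyl]oxolan-2-one | COc1ccc(C[C@H]2COC(=O)[C@H]2COC(c2ccccc2)(c2ccccc2)c2ccccc2)cc1O[Si](C)(C)C(C)(C)C
F8 | step 8 | (2R,3S)-2-{[3-(tert-butyldimethylsilyloxy)-4-methoxyphenyl]methyl}-3-[(trityloxy)methyl]butane-1,4-diol | COc1ccc(C[C@@H](CO)[C@@H](CO)COC(c2ccccc2)(c2ccccc2)c2ccccc2)cc1O[Si](C)(C)C(C)(C)C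
F9 | step 8 | tert-butyl(2-methoxy-5-{[(3R,4S)-4-[(trityloxy)methyl]oxolan-3-yl]methyl}phenoxy)dimethylsilane (trityl ether of 14) | COc1ccc(C[C@H]2COC[C@H]2COC(c2ccccc2)(c2ccccc2)c2ccccc2)cc1O[Si](C)(C)C(C)(C)C
A1 | alternative 1 | 2,5-dihydrofuran | C1C=CCO1
A2 | alternative 1 | 2-[3-(tert-butyldimethylsilyloxy)-4-methoxyphenyl]-1-(trans-2,5-dimethylpyrrolidin-1-yl)ethan-1-one (one enantiomer; the structure does not show the hand of the auxiliary) | COc1ccc(CC(=O)N2C(C)CCC2C)cc1O[Si](C)(C)C(C)(C)C
A3 | alternative 1 | cis-fused 7-[3-(tert-butyldimethylsilyloxy)-4-methoxyphenyl]-3-oxabicyclo[3.2.0]heptan-6-one | O=C1[C@H](c2ccc(OC)c(O[Si](C)(C)C(C)(C)C)c2)[C@H]2COC[C@@H]12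
A4 | alternative 1 | [3-(tert-butyldimethylsilyloxy)-4-methoxyphenyl][(3S,4R)-4-{[3-(tert-butyldimethylsilyloxy)-4-methoxyphenyl]methyl}oxolan-3-yl]methanone | COc1ccc(C[C@H]2COC[C@H]2C(=O)c2ccc(OC)c(O[Si](C)(C)C(C)(C)C)c2)cc1O[Si](C)(C)C(C)(C)C
A5 | alternative 2 | (S)-5-[3-(benzyloxy)-4-methoxyphenyl]furan-2(5H)-one | O=C1C=C[C@@H](c2ccc(OC)c(OCc3ccccc3)c2)O1
A6 | alternative 2 | chloromethyl (trimethylsilyl)methyl ether | C[Si](C)(C)COCCl
A7 | alternative 2 | cis-fused 4-[3-(benzyloxy)-4-methoxyphenyl]-3,7-dioxabicyclo[3.3.0]octan-2-one, aryl group exo | O=C1O[C@H](c2ccc(OC)c(OCc3ccccc3)c2)[C@H]2COC[C@@H]12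
A8 | alternative 2 | (3S,4R)-4-(3-hydroxy-4-methoxybenzyl)oxolane-3-carboxylic acid | COc1ccc(C[C@H]2COC[C@H]2C(O)=O)cc1O
A9 | alternative 3 | allyl 2-bromo-3-(tert-butyldimethylsilyloxy)-3-[3-(tert-butyldimethylsilyloxy)-4-methoxyphenyl]propyl ether, C7 configured as in the target, bromide carbon unspecified | COc1ccc([C@@H](O[Si](C)(C)C(C)(C)C)C(Br)COCC=C)cc1O[Si](C)(C)C(C)(C)C
A10 | alternative 3 | tris(tert-butyldimethylsilyl) ether of 20 | COc1ccc(C[C@H]2COC[C@H]2[C@H](O[Si](C)(C)C(C)(C)C)c2ccc(OC)c(O[Si](C)(C)C(C)(C)C)c2)cc1O[Si](C)(C)C(C)(C)C
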